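If one target takes one partner, a flask cannot make more target than it was charged partner, and noon, at 0.500 equiv, has that ceiling. Yet Thursday's run lost 36.5% of its substrate in 60.0 min and showed 14.7% of target, and those two numbers did not seem to belong to one reaction.

| flask | substrate | partner | remark | time |
|---|---|---|---|---|
| Thursday's | 0.30 M | 0.50 equiv | run made earlier |  |
| Monday's | 0.40 M | 0.50 equiv | run made earlier |  |
| noon | 0.20 M | 0.500 equiv |  | 3.0 h |
| autumn | 0.20 M | 0.800 equiv |  | 3.0 h |
| spring | 0.20 M | 1.20 equiv |  | 3.0 h |

| run | time / min | target / % | substrate / % |
|---|---|---|---|
| Thursday's | 8.00 | 2.5 | 93.4 |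
| Thursday's | 20.0 | 4.6 | 83.9 |
| Thursday's | 40.0 | 10.8 | 72.6 |
| Thursday's | 60.0 | 14.7 | 63.5 |
| Monday's | 8.00 | 2.7 | 91.8 |
| Monday's | 20.0 | 4.9 | 81.3 |
| Monday's | 40.0 | 10.3 | 69.3 |
| Monday's | 60.0 | 15.7 | 59.8 |

(scatter of a reading: 0.5 percentage points)

- the earlier runs were read with a standard deviation of 0.5 percentage points
- a reading or a percentage of target counts all its forms, free or not
- "hardly changes" means that all values lie within two and a half points (for a concentration: within two and a half percent of the largest)

- amount of target at the end, in percent of the substrate charged for noon, autumn, spring, in this order
- how that number moves from the first to the last of them (rises all the way / hardly changes / falls all the way / falls, then rises / rises, then falls)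

I cleared this up by counting. The gap between substrate lost and target made was 21.8% on Thursday and 24.5% on Monday, so substrate was also leaving by a second road. I assumed that each substrate lost, by either road, claimed one partner.

I then drew a straight line through the logarithmic loss rates at 0.30 M and 0.40 M and read κ, the loss rate at 0.20 M and 0.50 equiv, as 0.00657 /min, a reading that carries the scatter of the runs. Holding κ steady over the run, I estimated the crossing charge x*, the equivalents of partner equal to the fraction of substrate lost by the end of the run, as 0.693. Noon lies below x*, so I expected its partner to be used up before 3.0 h. Spring lies above x*, so I expected partner to stand over there. The gap had grown from Thursday to Monday as both concentrations rose, so I expected extra partner above x* to feed the second road, and the row to rise and then fall, turning near x*.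

The forecast differed: it gave 38%, 38% and 38%, so hardly changes, taking “a substrate-limited step, zero order in partner”.

The flasks gave 29.1%, 34.1% and 27.6%: rises, then falls.

    substrate ⇌ tautomer (K = 1.00, k = 7.07 × 10⁻⁵ /s)
    substrate + partner → isomer of the product A (k = 6.63 × 10⁻⁴ /M/s)
    partner + tautomer → target (k = 1.35 /M/s)
    target ⇌ isomer of the product B (K = 0.674, k = 7.76 × 10⁻⁴ /s)
    crystals ⇌ target, rate k5*(cs5 - [target]) while solid is left; crystals form when [target] > cs5 (solubility = 18.0 mM, k = 0.00578 /s)

The row turned at 0.67 equiv, close to x*. Noon, below x*, ended with 0% of its partner, the limiting reagent, and 40% of its substrate. In noon at 1.12 h, partner went to target 3.7 times as fast as to isomer of the product A. Spring, above x*, ended with 32% of its partner left, and with isomer of the product A at 47.6% against target at 27.6%.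

The earlier runs and the new flask are simulated for an exercise; noise was put on by code.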